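**Retrosynthetic overview**
- Cyclohexene ring (formed last): ring-closing metathesis of two 1,1-disubstituted alkenes makes the tetrasubstituted C5=C10 bond of the fully functionalised seco-precursor.
- Key C6–C7 bond: the aldehyde carbon C6 is joined to the lactone β-carbon C7 with a butenolide allylstannane used as a lactone homoenolate equivalent. This one step sets C6 and C7 from C8 and creates the exocyclic methylene.
- γ-Lactone ring (formed first, as a butenolide): metathesis of a 2-(bromomethyl)acrylate ester; C8 comes from a catalytic asymmetric allylation of cinnamaldehyde.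
- Side chain and C4: (S)-citronellal, cut down to an acetoxy aldehyde and α-methylenated.
- The acetate and the isobutyrate are carried from the start; no protecting group is used on the main route.

Locants used: lactone C12(=O)–C11(=C13H2)–C7–C8–O; ring C5 (side chain), C6 (OH), C7, C8, C9 (CH2), C10 (C14H2–O-isobutyrate); side chain C4 (CH3), C3, C2, C1 (OAc).

Assumption: transient metal alkoxides and organometallic species (allylchromium, π-allylpalladium, boron alkoxides) are not numbered; every covalent intermediate carried on without isolation is.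
Assumption: in step 5 the ligand antipode is the one that delivers the allyl group to the Re face of the aldehyde (checked on 12 by Mosher ester analysis).

**Route**

Step 1
Reactants: 1 (S)-citronellal [(3S)-3,7-dimethyloct-6-enal]
Product: 3 (4S)-6,6-dimethoxy-4-methylhexan-1-ol, via dimethyl acetal 2 (not isolated)
Conditions: HC(OMe)3, MeOH, PPTS (cat.), 0 °C to rt; NaHCO3; then O3, CH2Cl2/MeOH, −78 °C; then NaBH4, −78 °C to rt
Reagents that add atoms: trimethyl orthoformate, COC(OC)OC; ozone, [O-][O+]=O
Why: Acid-catalysed acetalisation masks the aldehyde, then ozonolysis of the trisubstituted alkene with reductive (NaBH4) work-up gives the primary alcohol; the methyl-bearing stereocentre of citronellal is untouched and becomes C4 (S).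

Step 2
Reactants: 3 (4S)-6,6-dimethoxy-4-methylhexan-1-ol
Product: 5 (4S)-4-methyl-6-oxohexyl acetate, via acetal acetate 4 (not isolated)
Conditions: Ac2O, pyridine, DMAP (cat.), CH2Cl2, 0 °C to rt; then 1 M aq. HCl, THF, rt
Reagents that add atoms: acetic anhydride, CC(=O)OC(C)=O; water, O
Why: DMAP-catalysed O-acetylation followed in the same flask by acid-catalysed acetal hydrolysis; the primary acetate survives dilute acid and no stereocentre is involved.

Step 3
Reactants: 5 (4S)-4-methyl-6-oxohexyl acetate
Product: 6 (4S)-5-formyl-4-methylhex-5-en-1-yl acetate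
Conditions: 37% aq. CH2O, pyrrolidine (10 mol %), EtCO2H (10 mol %), iPrOH, 45 °C
Reagents that add atoms: formaldehyde, C=O
Why: Amine-catalysed Mannich condensation and β-elimination (α-methylenation of an aldehyde); the enamine involves only C5/C6, so C4 keeps its configuration.

Step 4
Reactants: 7 3-bromo-2-(bromomethyl)prop-1-ene (3 equiv); 8 isobutyric acid (2-methylpropanoic acid)
Product: 9 2-(bromomethyl)prop-2-en-1-yl 2-methylpropanoate
Conditions: K2CO3, DMF, rt; excess 7 recovered by distillation
Reagents that add atoms: none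
Why: SN2 O-alkylation of potassium isobutyrate by the allylic dibromide; the threefold excess of 7 suppresses the diester.

Step 5
Reactants: 9 2-(bromomethyl)prop-2-en-1-yl 2-methylpropanoate; 10 (E)-cinnamaldehyde
Product: 12 (4R,5E)-4-hydroxy-2-methylidene-6-phenylhex-5-en-1-yl 2-methylpropanoate, via silyl ether 11 (not isolated)
Conditions: CrCl2 (10 mol %), 3,6-di-tert-butyl-1,8-bis(4-isopropyl-4,5-dihydrooxazol-2-yl)-9H-carbazole (12 mol %), Mn powder, iPr2NEt (30 mol %), Me3SiCl, THF, rt; then 1 M aq. HCl work-up
Reagents that add atoms: chlorotrimethylsilane, C[Si](C)(C)Cl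
Why: Catalytic enantioselective Nozaki–Hiyama–Kishi allylation: divalent chromium turns the allyl bromide into a trivalent allylchromium that adds 1,2 to the enal in a ligand-controlled closed transition state (Mn as reductant, Me3SiCl releasing the product as silyl ether 11, cleaved on work-up); Re-face attack sets the C8 carbinol as R.

Step 6
Reactants: 12 (4R,5E)-4-hydroxy-2-methylidene-6-phenylhex-5-en-1-yl 2-methylpropanoate; 13 2-(bromomethyl)acrylic acid
Product: 15 (3R,1E)-5-{[(2-methylpropanoyl)oxy]methyl}-1-phenylhexa-1,5-dien-3-yl 2-(bromomethyl)prop-2-enoate, via acid chloride 14 (not isolated)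
Conditions: 13, (COCl)2, DMF (cat.), CH2Cl2, 0 °C to rt, evaporate; then 12, 2,6-lutidine, CH2Cl2, −20 to 0 °C
Reagents that add atoms: oxalyl chloride, ClC(=O)C(=O)Cl
Why: Acylation of the secondary alcohol by the acid chloride with retention at C8; the hindered base is used because nucleophilic amines add SN2′ to 2-(bromomethyl)acrylates.

Step 7
Reactants: 15 (3R,1E)-5-{[(2-methylpropanoyl)oxy]methyl}-1-phenylhexa-1,5-dien-3-yl 2-(bromomethyl)prop-2-enoate
Product: 16 2-{[(2R)-4-(bromomethyl)-5-oxo-2,5-dihydrofuran-2-yl]methyl}prop-2-en-1-yl 2-methylpropanoate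
Conditions: second-generation Hoveyda–Grubbs catalyst RuCl2(H2IMes)(=CH-C6H4-2-OiPr) (5 mol %), CH2Cl2 (5 mM), 40 °C
Reagents that add atoms: none
Why: Ring-closing metathesis between the styryl alkene and the acrylate gives the butenolide (trisubstituted alkene) with loss of styrene; the side-chain 1,1-disubstituted alkene could only close to a cyclobutene or a tetrasubstituted six-membered lactone and is left alone, and C8 (R) is unaffected.

Step 8
Reactants: 16 2-{[(2R)-4-(bromomethyl)-5-oxo-2,5-dihydrofuran-2-yl]methyl}prop-2-en-1-yl 2-methylpropanoate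
Product: 17 2-({(2R)-5-oxo-4-[(tributylstannyl)methyl]-2,5-dihydrofuran-2-yl}methyl)prop-2-en-1-yl 2-methylpropanoate
Conditions: (Bu3Sn)2 (1.2 equiv), Pd2(dba)3 (2 mol %), THF, 0 °C to rt
Reagents that add atoms: hexabutylditin, CCCC[Sn](CCCC)(CCCC)[Sn](CCCC)(CCCC)CCCC
Why: Palladium-catalysed stannylation of an allylic bromide (oxidative addition of zerovalent palladium to a π-allyl complex, Sn–Sn transmetalation, reductive elimination at the unhindered CH2 terminus); base-free, so the acidic C8–H is not epimerised.

Step 9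
Reactants: 17 2-({(2R)-5-oxo-4-[(tributylstannyl)methyl]-2,5-dihydrofuran-2-yl}methyl)prop-2-en-1-yl 2-methylpropanoate; 6 (4S)-5-formyl-4-methylhex-5-en-1-yl acetate
Product: 18 (4S,6S)-6-hydroxy-4-methyl-5-methylidene-6-[(2R,3R)-4-methylidene-2-(2-{[(2-methylpropanoyl)oxy]methyl}prop-2-en-1-yl)-5-oxooxolan-3-yl]hexyl acetate
Conditions: BF3·OEt2 (2.5 equiv), CH2Cl2, −78 °C; then H2O (buffered work-up)
Reagents that add atoms: none
Why: Proposed new method: the 3-(stannylmethyl)butenolide acts as a homoenolate (d3) equivalent of the lactone, so the lactone β-carbon C7 and the aldehyde carbon C6, both normally electrophilic, are joined by a BF3-promoted SE2′ addition (closest known reactions: Lewis-acid additions of 2-(alkoxycarbonyl)allylstannanes and of crotylstannanes to aldehydes, and metal-mediated allylations with 3-(bromomethyl)furan-2(5H)-one); attack on the butenolide face opposite the C8 side chain gives C7 (R) and the trans lactone, the open antiperiplanar transition state with the aldehyde substituent turned away from C8 gives the syn adduct (C6 S, hydroxyl cis to C11 in the later ring), and the exocyclic methylene forms in the same event while the weakly nucleophilic side-chain alkenes stay inert at −78 °C.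

Step 10
Reactants: 18 (4S,6S)-6-hydroxy-4-methyl-5-methylidene-6-[(2R,3R)-4-methylidene-2-(2-{[(2-methylpropanoyl)oxy]methyl}prop-2-en-1-yl)-5-oxooxolan-3-yl]hexyl acetate
Product: 19 [(3aR,4S,7aR)-5-[(2S)-5-acetoxypentan-2-yl]-4-hydroxy-3-methylidene-2-oxo-2,3,3a,4,7,7a-hexahydro-1-benzofuran-6-yl]methyl 2-methylpropanoate (target)
Conditions: RuCl2[1,3-bis(2-methylphenyl)imidazolidin-2-ylidene](=CH-C6H4-2-OiPr) (10 mol % in two portions), 1,4-benzoquinone (20 mol %), toluene (2 mM), 80 °C, Ar sparge
Reagents that add atoms: none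
Why: Ring-closing metathesis of two 1,1-disubstituted alkenes to the tetrasubstituted cyclohexene with loss of ethene, helped by the free allylic hydroxyl and a small N-aryl carbene ligand made for hindered olefins; the α-methylene lactone could only close to a cyclobutene or a bridgehead alkene, and all four stereocentres are spectators.

**Compound list**

1 | (S)-citronellal, (3S)-3,7-dimethyloct-6-enal | O=CC[C@@H](C)CCC=C(C)C | starting material
2 | (6S)-8,8-dimethoxy-2,6-dimethyloct-2-ene | COC(OC)C[C@@H](C)CCC=C(C)C | intermediate (not isolated)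
3 | (4S)-6,6-dimethoxy-4-methylhexan-1-ol | COC(OC)C[C@@H](C)CCCO | intermediate
4 | (4S)-6,6-dimethoxy-4-methylhexyl acetate | COC(OC)C[C@@H](C)CCCOC(C)=O | intermediate (not isolated)
5 | (4S)-4-methyl-6-oxohexyl acetate | O=CC[C@@H](C)CCCOC(C)=O | intermediate
6 | (4S)-5-formyl-4-methylhex-5-en-1-yl acetate | C=C(C=O)[C@@H](C)CCCOC(C)=O | intermediate
7 | 3-bromo-2-(bromomethyl)prop-1-ene | C=C(CBr)CBr | starting material
8 | isobutyric acid | CC(C)C(=O)O | starting material
9 | 2-(bromomethyl)prop-2-en-1-yl 2-methylpropanoate | CC(C)C(=O)OCC(=C)CBr | intermediate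
10 | (E)-cinnamaldehyde | O=C/C=C/c1ccccc1 | starting material
11 | (4R,5E)-2-methylidene-6-phenyl-4-[(trimethylsilyl)oxy]hex-5-en-1-yl 2-methylpropanoate | CC(C)C(=O)OCC(=C)C[C@@H](O[Si](C)(C)C)/C=C/c1ccccc1 | intermediate (not isolated)
12 | (4R,5E)-4-hydroxy-2-methylidene-6-phenylhex-5-en-1-yl 2-methylpropanoate | CC(C)C(=O)OCC(=C)C[C@@H](O)/C=C/c1ccccc1 | intermediate
13 | 2-(bromomethyl)acrylic acid | OC(=O)C(=C)CBr | starting material
14 | 2-(bromomethyl)prop-2-enoyl chloride | ClC(=O)C(=C)CBr | intermediate (not isolated)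
15 | (3R,1E)-5-{[(2-methylpropanoyl)oxy]methyl}-1-phenylhexa-1,5-dien-3-yl 2-(bromomethyl)prop-2-enoate | CC(C)C(=O)OCC(=C)C[C@@H](OC(=O)C(=C)CBr)/C=C/c1ccccc1 | intermediate
16 | 2-{[(2R)-4-(bromomethyl)-5-oxo-2,5-dihydrofuran-2-yl]methyl}prop-2-en-1-yl 2-methylpropanoate | CC(C)C(=O)OCC(=C)C[C@@H]1C=C(CBr)C(=O)O1 | intermediate
17 | 2-({(2R)-5-oxo-4-[(tributylstannyl)methyl]-2,5-dihydrofuran-2-yl}methyl)prop-2-en-1-yl 2-methylpropanoate | CC(C)C(=O)OCC(=C)C[C@@H]1C=C(C[Sn](CCCC)(CCCC)CCCC)C(=O)O1 | intermediate
18 | (4S,6S)-6-hydroxy-4-methyl-5-methylidene-6-[(2R,3R)-4-methylidene-2-(2-{[(2-methylpropanoyl)oxy]methyl}prop-2-en-1-yl)-5-oxooxolan-3-yl]hexyl acetate | C=C1C(=O)O[C@H](CC(=C)COC(=O)C(C)C)[C@H]1[C@H](O)C(=C)[C@@H](C)CCCOC(C)=O | intermediate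
19 | [(3aR,4S,7aR)-5-[(2S)-5-acetoxypentan-2-yl]-4-hydroxy-3-methylidene-2-oxo-2,3,3a,4,7,7a-hexahydro-1-benzofuran-6-yl]methyl 2-methylpropanoate | C=C1C(=O)O[C@@H]2CC(COC(=O)C(C)C)=C([C@@H](C)CCCOC(C)=O)[C@@H](O)[C@@H]12 | target

**Step count and risks**

Total steps: 10. Longest linear sequence: 7 (steps 4 to 10); the citronellal branch (steps 1 to 3) joins at step 9.

Most likely to fail:

Step 10 (tetrasubstituted ring-closing metathesis with a sec-alkyl group on one alkene). Fallback: set out from 18 and silylate the C6 hydroxyl (Et3SiOTf, 2,6-lutidine, −78 °C) to the triethylsilyl ether F5. Close the ring with the molybdenum alkylidene Mo(=CHCMe2Ph)(=N-2,6-iPr2C6H3)[OCMe(CF3)2]2 in benzene at 60 °C, which is the more reactive carbene class for tetrasubstituted alkenes but needs the hydroxyl masked, to give the silyl ether of the target F6. HF·pyridine in THF then removes silicon and the route is rejoined at 19.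

Step 9 (reactivity of the electron-poor stannane and the syn/anti ratio at C6). Fallback: set out from 16 and 6 and couple them with CrCl2 in THF (Nozaki–Hiyama–Kishi reaction). Its closed chair transition state with the ring-locked E-type allylchromium is expected to give the anti adduct, the C6 epimer of 18, alcohol F3, with the same trans lactone. Mitsunobu inversion with chloroacetic acid (PPh3, DIAD, toluene, 0 °C) gives the inverted chloroacetate F4. Thiourea with NaHCO3 in ethanol removes the chloroacetyl group without touching the acetate, the isobutyrate or the lactone, and the route is rejoined at 18.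

Step 5 (enantioselectivity with the functionalised 2-substituted allyl bromide). Fallback: set out from 9 and 10 and run a zinc-mediated Barbier allylation (Zn, sat. aq. NH4Cl/THF) to the racemic alcohol F1. Dess–Martin periodinane (NaHCO3-buffered) gives the enone F2. Reduction with (S)-2-methyl-CBS-oxazaborolidine (10 mol %) and catecholborane in toluene at −78 °C, with the styryl group as the large substituent, gives the R carbinol and the route is rejoined at 12.

**Further compounds**

F1 | step 5 | racemic (5E)-4-hydroxy-2-methylidene-6-phenylhex-5-en-1-yl 2-methylpropanoate | CC(C)C(=O)OCC(=C)CC(O)/C=C/c1ccccc1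
F2 | step 5 | (5E)-2-methylidene-4-oxo-6-phenylhex-5-en-1-yl 2-methylpropanoate | CC(C)C(=O)OCC(=C)CC(=O)/C=C/c1ccccc1
F3 | step 9 | C6 epimer of 18, (4S,6R)-6-hydroxy-4-methyl-5-methylidene-6-[(2R,3R)-4-methylidene-2-(2-{[(2-methylpropanoyl)oxy]methyl}prop-2-en-1-yl)-5-oxooxolan-3-yl]hexyl acetate | C=C1C(=O)O[C@H](CC(=C)COC(=O)C(C)C)[C@H]1[C@@H](O)C(=C)[C@@H](C)CCCOC(C)=O
F4 | step 9 | C6 chloroacetate of 18 (C6 configured as in 18) | C=C1C(=O)O[C@H](CC(=C)COC(=O)C(C)C)[C@H]1[C@H](OC(=O)CCl)C(=C)[C@@H](C)CCCOC(C)=O
F5 | step 10 | C6 triethylsilyl ether of 18 | C=C1C(=O)O[C@H](CC(=C)COC(=O)C(C)C)[C@H]1[C@H](O[Si](CC)(CC)CC)C(=C)[C@@H](C)CCCOC(C)=O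
F6 | step 10 | C6 triethylsilyl ether of 19 | C=C1C(=O)O[C@@H]2CC(COC(=O)C(C)C)=C([C@@H](C)CCCOC(C)=O)[C@@H](O[Si](CC)(CC)CC)[C@@H]12
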